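**Retrosynthetic overview**

1. The feature that decides the route is the quaternary C8 of ring A, which carries two prenyl groups between the C7 ketone and the enol-ether carbon C8a. The unit C7(=O)–C8–CH2–CH=CMe2 is a Claisen retron, and it is present twice.
2. Last disconnection: the C2–phenyl bond, by catalyst-controlled conjugate addition of phenylboronic acid to the achiral dearomatised chromone 10. The base-labile C2 centre is thus made after all heating.
3. Key disconnection: the C8–CH2 bond of the second prenyl group, by a dearomative [3,3] shift from O7 of the 7-(1,1-dimethylallyl) ether 9 of an 8-prenylchromone. Ring A of a flat chromone becomes the cyclohexadienone.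
4. The first prenyl group enters C8 by the same O7-to-C8 relay (ordinary aromatic Claisen). Each ether comes from a palladium-catalysed O-tert-prenylation.
5. Ring order: ring A is bought as an acetophenone, ring C (γ-pyrone) is closed first with a one-carbon unit, ring A is then dearomatised, and C2 is set last.

Key step: step 5

Remarks on the chemistry:
- Assumption: the facial sense of the palladium pyridine-oxazoline catalyst on 10 follows that known for chromones, where the (S)-ligand gives (R)-2-arylchroman-4-ones. The (R)-ligand is therefore specified; the antipode would be used if the sense were reversed on this substrate.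
- Carbonate 5 is taken as a purchasable reagent.

**Step 1**
Reactants: 1 1-(2,4-dihydroxy-6-methoxyphenyl)ethan-1-one; 2 N,N-dimethylformamide dimethyl acetal
Product: 4 7-hydroxy-5-methoxy-4H-chromen-4-one, via enaminone 3 (not isolated)
Conditions: 2 (1.3 equiv), toluene, 80 °C; then 2 M aq. HCl, CH2Cl2, rt
Reagents that add atoms: N,N-dimethylformamide dimethyl acetal (2), COC(OC)N(C)C
Why: Condensation of the acetyl methyl group with the amide acetal gives the enaminone, and acid then drives addition–elimination by the only hydroxyl ortho to the side chain (chromone synthesis from a 2-hydroxyacetophenone enaminone), so the methoxy group ends at C5 and the free hydroxyl at C7.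

**Step 2**
Reactants: 4 7-hydroxy-5-methoxy-4H-chromen-4-one; 5 tert-butyl (2-methylbut-3-en-2-yl) carbonate
Product: 6 5-methoxy-7-[(2-methylbut-3-en-2-yl)oxy]-4H-chromen-4-one
Conditions: 5 (1.5 equiv), Pd(PPh3)4 (3 mol%), THF, 0 °C to rt
Reagents that add atoms: tert-butyl (2-methylbut-3-en-2-yl) carbonate (5), C=CC(C)(C)OC(=O)OC(C)(C)C
Why: Tsuji–Trost O-allylation, in which the 1,1-dimethylallyl palladium cation formed by ionisation and decarboxylation of the tertiary carbonate is captured by the acidic 7-phenoxide at its more substituted terminus under kinetic control, which should give the tertiary ether.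

**Step 3**
Reactants: 6 5-methoxy-7-[(2-methylbut-3-en-2-yl)oxy]-4H-chromen-4-one
Product: 8 7-hydroxy-5-methoxy-8-(3-methylbut-2-en-1-yl)-4H-chromen-4-one, via ortho-dienone 7 (not isolated)
Conditions: xylenes, 130 °C, argon
Reagents that add atoms: none
Why: Aromatic Claisen rearrangement with allyl inversion turns the 1,1-dimethylallyl ether into a C-prenyl group; as with 7-allyloxychromones the shift should go to C8, because the γ-pyrone ring keeps C4a=C8a and leaves the higher π-bond order in C7–C8, while C6 is screened by the 5-methoxy group, and dienone 7 then enolises to the phenol.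

**Step 4**
Reactants: 8 7-hydroxy-5-methoxy-8-(3-methylbut-2-en-1-yl)-4H-chromen-4-one; 5 tert-butyl (2-methylbut-3-en-2-yl) carbonate
Product: 9 5-methoxy-8-(3-methylbut-2-en-1-yl)-7-[(2-methylbut-3-en-2-yl)oxy]-4H-chromen-4-one
Conditions: 5 (1.5 equiv), Pd(PPh3)4 (3 mol%), THF, 0 °C
Reagents that add atoms: tert-butyl (2-methylbut-3-en-2-yl) carbonate (5), C=CC(C)(C)OC(=O)OC(C)(C)C
Why: The same Tsuji–Trost O-allylation as in step 2, in which attack through oxygen is little affected by the ortho prenyl group and the low temperature should keep the tertiary ether from ionising again.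

**Step 5**
Reactants: 9 5-methoxy-8-(3-methylbut-2-en-1-yl)-7-[(2-methylbut-3-en-2-yl)oxy]-4H-chromen-4-one
Product: 10 5-methoxy-8,8-bis(3-methylbut-2-en-1-yl)-4H-chromene-4,7(8H)-dione
Conditions: degassed toluene, 100 °C, argon
Reagents that add atoms: none
Why: Proposed new method: a concerted suprafacial [3,3] shift through a chair transition state breaks the O7–CMe2 bond of the aryl tert-allyl ether and joins the vinyl CH2 terminus to C8, so that allyl inversion delivers a second normal prenyl group and the ring A phenol ether becomes the C7 ketone of a cyclohexa-2,4-dienone; the closest known reaction types are the dearomative Claisen rearrangement of 1-substituted 2-naphthyl allyl ethers to 1,1-disubstituted naphthalen-2(1H)-ones and the C8-selective Claisen rearrangement of 7-allyloxychromones. No ring is closed (rings A and C are kept and ring A is dearomatised) and no stereocentre is formed, since C8 carries two identical prenyl groups. The step needs selectivity for C8 over C6: the γ-pyrone ring retains C4a=C8a, which localises ring A as C7=C8 and C5=C6 (the rule that sends 2-naphthyl ethers to C1), whereas a shift to C6 would have to break the pyrone conjugation and pass the 5-methoxy group that flanks C6. Unlike the usual ortho-dienone, 10 has no hydrogen at C8 and cannot enolise, and it is stabilised twice over, as the vinylogous ester O5–C5=C6–C7=O and as an intact γ-pyrone, so it should be the resting point of the rearrangement and not revert. The ether is di-ortho-substituted and twisted, which should lower the barrier and allow a temperature at which loss of isoprene and migration to C6 stay slow.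

**Step 6**
Reactants: 10 5-methoxy-8,8-bis(3-methylbut-2-en-1-yl)-4H-chromene-4,7(8H)-dione; 11 phenylboronic acid
Product: 12 griffinone A, (2S)-5-methoxy-8,8-bis(3-methylbut-2-en-1-yl)-2-phenyl-2,3-dihydro-4H-chromene-4,7(8H)-dione
Conditions: 11 (2 equiv), Pd(OCOCF3)2 (10 mol%), (R)-4-tert-butyl-2-(pyridin-2-yl)-4,5-dihydrooxazole (12 mol%), NH4PF6 (30 mol%), H2O (5 equiv), ClCH2CH2Cl, 60 °C
Reagents that add atoms: phenylboronic acid (11), OB(O)c1ccccc1
Why: Asymmetric conjugate addition of an arylboronic acid to a chromone-type enone by a cationic divalent palladium pyridine-oxazoline complex (transmetalation, enantio-determining insertion of C2=C3 into the Pd–Ph bond, protonolysis of the palladium enolate), in which C2 is the only unhindered β-carbon (C5 and C8a are fully substituted), the (R)-ligand should deliver phenyl to the face that gives 2S, and the base-free medium leaves no path for retro-oxa-Michael racemisation of the new centre.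

**Compound list**

1 | 1-(2,4-dihydroxy-6-methoxyphenyl)ethan-1-one | CC(=O)c1c(O)cc(O)cc1OC | starting material
2 | N,N-dimethylformamide dimethyl acetal | COC(OC)N(C)C | starting material
3 | (E)-1-(2,4-dihydroxy-6-methoxyphenyl)-3-(dimethylamino)prop-2-en-1-one | CN(C)/C=C/C(=O)c1c(O)cc(O)cc1OC | intermediate
4 | 7-hydroxy-5-methoxy-4H-chromen-4-one | O=c1ccoc2cc(O)cc(OC)c12 | intermediate
5 | tert-butyl (2-methylbut-3-en-2-yl) carbonate | C=CC(C)(C)OC(=O)OC(C)(C)C | starting material
6 | 5-methoxy-7-[(2-methylbut-3-en-2-yl)oxy]-4H-chromen-4-one | O=c1ccoc2cc(OC(C)(C)C=C)cc(OC)c12 | intermediate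
7 | 5-methoxy-8-(3-methylbut-2-en-1-yl)-4H-chromene-4,7(8H)-dione (racemic at C8) | COC1=CC(=O)C(CC=C(C)C)C2=C1C(=O)C=CO2 | intermediate
8 | 7-hydroxy-5-methoxy-8-(3-methylbut-2-en-1-yl)-4H-chromen-4-one | O=c1ccoc2c(CC=C(C)C)c(O)cc(OC)c12 | intermediate
9 | 5-methoxy-8-(3-methylbut-2-en-1-yl)-7-[(2-methylbut-3-en-2-yl)oxy]-4H-chromen-4-one | O=c1ccoc2c(CC=C(C)C)c(OC(C)(C)C=C)cc(OC)c12 | intermediate
10 | 5-methoxy-8,8-bis(3-methylbut-2-en-1-yl)-4H-chromene-4,7(8H)-dione | COC1=CC(=O)C(CC=C(C)C)(CC=C(C)C)C2=C1C(=O)C=CO2 | intermediate
11 | phenylboronic acid | OB(O)c1ccccc1 | starting material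
12 | griffinone A, (2S)-5-methoxy-8,8-bis(3-methylbut-2-en-1-yl)-2-phenyl-2,3-dihydro-4H-chromene-4,7(8H)-dione | COC1=CC(=O)C(CC=C(C)C)(CC=C(C)C)C2=C1C(=O)C[C@@H](c1ccccc1)O2 | target

**Step count and risk**

Total step count: 6. Longest linear sequence: 6.

Steps most likely to fail:

1. Step 5 (proposed method). The [3,3] shift may go to C6 instead, after which enolisation makes the wrong regiochemistry irreversible, or the tertiary ether may ionise and lose isoprene before it rearranges. The fallback uses known chemistry and runs from 8 back to 10: a palladium-catalysed intermolecular allylic dearomatisation, in which phenol 8 is treated with tert-butyl (3-methylbut-2-en-1-yl) carbonate and Pd(PPh3)4 in toluene at room temperature to 50 °C. This Tsuji–Trost C-allylation is established for 1-substituted 2-naphthols and for C-prenylated acylphloroglucinols. O-allylation of the acidic phenol is reversible under zerovalent palladium, whereas attack of C8 on the unsubstituted terminus of the prenyl palladium cation is not, so the mixture should drain into 10. This fallback makes no new compound (F0).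

2. Step 6. Insertion into the pyrone-type C2=C3 bond may be slow, it may take place at C5 with loss of methoxide, or facial discrimination may be poor on this hindered substrate. The fallback runs from 8 and rejoins the route at 12. The conjugate addition is moved to the aromatic chromone 8, a substrate class on which this catalysis is established (same catalyst, phenylboronic acid 11), to give (S)-7-hydroxy-5-methoxy-8-(3-methylbut-2-en-1-yl)-2-phenylchroman-4-one F1. O-tert-prenylation with 5 and Pd(PPh3)4 at 0 °C gives (S)-5-methoxy-8-(3-methylbut-2-en-1-yl)-7-[(2-methylbut-3-en-2-yl)oxy]-2-phenylchroman-4-one F2. The dearomative [3,3] shift is then run on the flavanone in toluene at 100 °C and should give 12 directly. All three operations are free of strong base, so C2 should be kept. The bias for C8 is expected to be smaller without the γ-pyrone, so separation from the product of migration to C6 would be needed.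

3. Step 3. Part of the allyl group may migrate to C6, or the tertiary ether may be cleaved by ionisation before it rearranges. The fallback runs from 1 back to 8. The first prenyl group is placed on the acetophenone, where C3 between the two hydroxyl groups is the most nucleophilic carbon (prenyl bromide, one equivalent, aq. KOH, 0 °C; classical C-prenylation), to give 1-[2,4-dihydroxy-6-methoxy-3-(3-methylbut-2-en-1-yl)phenyl]ethan-1-one F3. Treatment with 2 as in step 1 gives (E)-1-[2,4-dihydroxy-6-methoxy-3-(3-methylbut-2-en-1-yl)phenyl]-3-(dimethylamino)prop-2-en-1-one F4, which closes with dilute acid to 8. Only the 2-hydroxyl can close the pyrone ring, so the prenyl group must end at C8.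

**Further compounds**

F0 | step 5 | none | none
F1 | step 6 | (S)-7-hydroxy-5-methoxy-8-(3-methylbut-2-en-1-yl)-2-phenylchroman-4-one | COc1cc(O)c(CC=C(C)C)c2c1C(=O)C[C@@H](c1ccccc1)O2
F2 | step 6 | (S)-5-methoxy-8-(3-methylbut-2-en-1-yl)-7-[(2-methylbut-3-en-2-yl)oxy]-2-phenylchroman-4-one | COc1cc(OC(C)(C)C=C)c(CC=C(C)C)c2c1C(=O)C[C@@H](c1ccccc1)O2
F3 | step 3 | 1-[2,4-dihydroxy-6-methoxy-3-(3-methylbut-2-en-1-yl)phenyl]ethan-1-one | CC(=O)c1c(O)c(CC=C(C)C)c(O)cc1OC
F4 | step 3 | (E)-1-[2,4-dihydroxy-6-methoxy-3-(3-methylbut-2-en-1-yl)phenyl]-3-(dimethylamino)prop-2-en-1-one | CN(C)/C=C/C(=O)c1c(O)c(CC=C(C)C)c(O)cc1OC
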